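**Retrosynthetic overview**

- The target comes from hydrolysis of a C-6 vinylogous acyl fluoride, itself the product of a dearomatising [3,3] Claisen rearrangement of an aryl 1,1-dimethylallyl ether. The rearrangement makes the C-3a–prenyl bond and the quaternary centre, anti to the C-2 side chain; fluorine stands in for the C-6 oxygen until the last operation.
- The aryl ether comes from a fully substituted 6-fluoro-2,3-dihydrobenzofuran: isobutyryl by ortho-metalation/acylation, dihydrofuran ring by intramolecular SNAr of a side-chain alkoxide on the one fluorine next to it (C–O bond of the stereocentre kept).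
- Both C5 side chains come from 1-(benzyloxy)-3,5-difluorobenzene and two equivalents of methyl (S)-glycidate (fluorine-directed metalation, copper-catalysed epoxide opening, MeMgBr). The first diol is closed to the oxirane with inversion, the second is cyclised with retention.
- Ring order: oxirane (step 2), dihydrofuran (step 4), cyclohexadienone by dearomatisation of the benzene ring (step 8).

Assumption: the enolised β-triketone is one compound whichever tautomer is drawn, and both starting materials and all reagents are catalogue chemicals.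

**Step 1**
Reactants: 1 1-(benzyloxy)-3,5-difluorobenzene; 2 methyl (2S)-oxirane-2-carboxylate
Product: 6 (2S)-1-[4-(benzyloxy)-2,6-difluorophenyl]-3-methylbutane-2,3-diol, via aryllithium 3 (not isolated), via arylmagnesium bromide 4 (not isolated), via hydroxy ester 5 (not isolated)
Conditions: n-BuLi, THF, −78 °C; MgBr2·OEt2; CuBr·SMe2 (10 mol %), 2, −78 → −30 °C; then MeMgBr (3.5 equiv), −30 → 0 °C
Reagents that add atoms: methylmagnesium bromide, C[Mg]Br
Why: Directed ortho-lithiation occurs between the two fluorines, the derived Grignard reagent opens the glycidate at its CH2 terminus under monovalent-copper catalysis without touching the stereocentre, and Grignard addition to the ester gives the tertiary carbinol.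

**Step 2**
Reactants: 6 (2S)-1-[4-(benzyloxy)-2,6-difluorophenyl]-3-methylbutane-2,3-diol
Product: 8 (2R)-2-{[4-(benzyloxy)-2,6-difluorophenyl]methyl}-3,3-dimethyloxirane, via secondary mesylate 7 (not isolated)
Conditions: MsCl, Et3N, CH2Cl2, −10 °C; then K2CO3, MeOH, 25 °C
Reagents that add atoms: none
Why: Only the secondary hydroxyl is sulfonylated and the neighbouring tertiary alkoxide displaces it in a 3-exo intramolecular Williamson etherification with inversion, turning the (S)-carbinol into the (R)-oxirane carbon of the target.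

**Step 3**
Reactants: 8 (2R)-2-{[4-(benzyloxy)-2,6-difluorophenyl]methyl}-3,3-dimethyloxirane; 2 methyl (2S)-oxirane-2-carboxylate
Product: 12 (2S)-1-[6-(benzyloxy)-3-{[(2R)-3,3-dimethyloxiran-2-yl]methyl}-2,4-difluorophenyl]-3-methylbutane-2,3-diol, via aryllithium 9 (not isolated), via arylmagnesium bromide 10 (not isolated), via hydroxy ester 11 (not isolated)
Conditions: lithium 2,2,6,6-tetramethylpiperidide, THF, −78 °C; MgBr2·OEt2; CuBr·SMe2 (10 mol %), 2, −78 → −30 °C; then MeMgBr (3.5 equiv), −30 → 0 °C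
Reagents that add atoms: methylmagnesium bromide, C[Mg]Br
Why: Directed ortho-metalation with a non-nucleophilic amide takes one of the two equivalent C–H positions between F and OBn, and the same copper-catalysed glycidate opening and Grignard addition install the second (S)-diol chain with its stereocentre taken unchanged from 2.

**Step 4**
Reactants: 12 (2S)-1-[6-(benzyloxy)-3-{[(2R)-3,3-dimethyloxiran-2-yl]methyl}-2,4-difluorophenyl]-3-methylbutane-2,3-diol
Product: 13 2-[(2S)-4-(benzyloxy)-7-{[(2R)-3,3-dimethyloxiran-2-yl]methyl}-6-fluoro-2,3-dihydro-1-benzofuran-2-yl]propan-2-ol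
Conditions: NaH, DMF, 70 °C
Reagents that add atoms: none
Why: The secondary alkoxide displaces the only fluorine ortho to its chain (activated by the meta fluorine) in a 5-exo intramolecular SNAr, and because the C–O bond of the carbinol is kept the new ring carbon C-2 is (S).

**Step 5**
Reactants: 13 2-[(2S)-4-(benzyloxy)-7-{[(2R)-3,3-dimethyloxiran-2-yl]methyl}-6-fluoro-2,3-dihydro-1-benzofuran-2-yl]propan-2-ol
Product: 15 1-[(2S)-4-(benzyloxy)-7-{[(2R)-3,3-dimethyloxiran-2-yl]methyl}-6-fluoro-2-(2-hydroxypropan-2-yl)-2,3-dihydro-1-benzofuran-5-yl]-2-methylpropan-1-one, via dilithio species 14 (not isolated)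
Conditions: lithium 2,2,6,6-tetramethylpiperidide (2.2 equiv), THF, −78 °C; then iPrC(O)N(OMe)Me, −78 → 0 °C
Reagents that add atoms: N-methoxy-N,2-dimethylpropanamide, CC(C)C(=O)N(C)OC
Why: After deprotonation of the tertiary alcohol the single remaining ring C–H, flanked by F and OBn, is lithiated (directed ortho-metalation) and the aryllithium is acylated once in a Weinreb ketone synthesis.

**Step 6**
Reactants: 15 1-[(2S)-4-(benzyloxy)-7-{[(2R)-3,3-dimethyloxiran-2-yl]methyl}-6-fluoro-2-(2-hydroxypropan-2-yl)-2,3-dihydro-1-benzofuran-5-yl]-2-methylpropan-1-one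
Product: 16 1-[(2S)-7-{[(2R)-3,3-dimethyloxiran-2-yl]methyl}-6-fluoro-4-hydroxy-2-(2-hydroxypropan-2-yl)-2,3-dihydro-1-benzofuran-5-yl]-2-methylpropan-1-one
Conditions: H2 (1 atm), 10 % Pd/C, EtOAc, 25 °C
Reagents that add atoms: none
Why: Hydrogenolysis of the benzyl ether frees the C-4 phenol while the aryl fluoride, the non-benzylic trisubstituted oxirane and the hindered aryl ketone are left alone.

**Step 7**
Reactants: 16 1-[(2S)-7-{[(2R)-3,3-dimethyloxiran-2-yl]methyl}-6-fluoro-4-hydroxy-2-(2-hydroxypropan-2-yl)-2,3-dihydro-1-benzofuran-5-yl]-2-methylpropan-1-one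
Product: 17 1-[(2S)-7-{[(2R)-3,3-dimethyloxiran-2-yl]methyl}-6-fluoro-2-(2-hydroxypropan-2-yl)-4-[(2-methylbut-3-en-2-yl)oxy]-2,3-dihydro-1-benzofuran-5-yl]-2-methylpropan-1-one
Conditions: tert-butyl 2-methylbut-3-en-2-yl carbonate (1.5 equiv), Pd(PPh3)4 (5 mol %), THF, 0 °C
Reagents that add atoms: tert-butyl 2-methylbut-3-en-2-yl carbonate, CC(C)(C)OC(=O)OC(C)(C)C=C
Why: In this decarboxylative Tsuji–Trost-type allylic etherification with zerovalent palladium the only phenoxide attacks the 1,1-dimethylallyl–palladium cation at its tertiary terminus under kinetic control, giving the branched ether needed for the rearrangement.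

**Step 8**
Reactants: 17 1-[(2S)-7-{[(2R)-3,3-dimethyloxiran-2-yl]methyl}-6-fluoro-2-(2-hydroxypropan-2-yl)-4-[(2-methylbut-3-en-2-yl)oxy]-2,3-dihydro-1-benzofuran-5-yl]-2-methylpropan-1-one
Product: 19 (2S,3aR)-7-{[(2R)-3,3-dimethyloxiran-2-yl]methyl}-4-hydroxy-2-(2-hydroxypropan-2-yl)-3a-(3-methylbut-2-en-1-yl)-5-(2-methylpropanoyl)-3,3a-dihydro-1-benzofuran-6(2H)-one, via fluorodienone 18 (not isolated)
Conditions: PhMe, 100 °C; then THF–aq. NaHCO3, 25 °C, pH 6 buffer on work-up
Reagents that add atoms: water, O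
Why: The aromatic Claisen rearrangement ([3,3]) delivers the allyl unit as a prenyl group to the electron-rich C-3a through a chair transition state on the face opposite the 2-(2-hydroxypropan-2-yl) group (2,3a-trans, which sets C-3a; the minor 3a-epimer is removed by chromatography), and the vinylogous acyl fluoride left at C-6 is hydrolysed by addition–elimination to the enolised triketone.

**Compound list**

1 | 1-(benzyloxy)-3,5-difluorobenzene | Fc1cc(F)cc(OCc2ccccc2)c1 | starting material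
2 | methyl (2S)-oxirane-2-carboxylate (methyl (S)-glycidate) | COC(=O)[C@@H]1CO1 | starting material
3 | [4-(benzyloxy)-2,6-difluorophenyl]lithium | [Li]c1c(F)cc(OCc2ccccc2)cc1F | intermediate
4 | [4-(benzyloxy)-2,6-difluorophenyl]magnesium bromide | Br[Mg]c1c(F)cc(OCc2ccccc2)cc1F | intermediate
5 | methyl (2S)-3-[4-(benzyloxy)-2,6-difluorophenyl]-2-hydroxypropanoate (formed as its magnesium alkoxide) | COC(=O)[C@@H](O)Cc1c(F)cc(OCc2ccccc2)cc1F | intermediate
6 | (2S)-1-[4-(benzyloxy)-2,6-difluorophenyl]-3-methylbutane-2,3-diol | CC(C)(O)[C@@H](O)Cc1c(F)cc(OCc2ccccc2)cc1F | intermediate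
7 | (2S)-1-[4-(benzyloxy)-2,6-difluorophenyl]-3-hydroxy-3-methylbutan-2-yl methanesulfonate | CC(C)(O)[C@@H](OS(C)(=O)=O)Cc1c(F)cc(OCc2ccccc2)cc1F | intermediate
8 | (2R)-2-{[4-(benzyloxy)-2,6-difluorophenyl]methyl}-3,3-dimethyloxirane | CC1(C)O[C@@H]1Cc1c(F)cc(OCc2ccccc2)cc1F | intermediate
9 | [6-(benzyloxy)-3-{[(2R)-3,3-dimethyloxiran-2-yl]methyl}-2,4-difluorophenyl]lithium | [Li]c1c(F)c(C[C@H]2OC2(C)C)c(F)cc1OCc1ccccc1 | intermediate
10 | [6-(benzyloxy)-3-{[(2R)-3,3-dimethyloxiran-2-yl]methyl}-2,4-difluorophenyl]magnesium bromide | Br[Mg]c1c(F)c(C[C@H]2OC2(C)C)c(F)cc1OCc1ccccc1 | intermediate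
11 | methyl (2S)-3-[6-(benzyloxy)-3-{[(2R)-3,3-dimethyloxiran-2-yl]methyl}-2,4-difluorophenyl]-2-hydroxypropanoate (formed as its magnesium alkoxide) | COC(=O)[C@@H](O)Cc1c(F)c(C[C@H]2OC2(C)C)c(F)cc1OCc1ccccc1 | intermediate
12 | (2S)-1-[6-(benzyloxy)-3-{[(2R)-3,3-dimethyloxiran-2-yl]methyl}-2,4-difluorophenyl]-3-methylbutane-2,3-diol | CC(C)(O)[C@@H](O)Cc1c(F)c(C[C@H]2OC2(C)C)c(F)cc1OCc1ccccc1 | intermediate
13 | 2-[(2S)-4-(benzyloxy)-7-{[(2R)-3,3-dimethyloxiran-2-yl]methyl}-6-fluoro-2,3-dihydro-1-benzofuran-2-yl]propan-2-ol | CC(C)(O)[C@@H]1Cc2c(O1)c(C[C@H]3OC3(C)C)c(F)cc2OCc2ccccc2 | intermediate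
14 | O-lithio, 5-lithio derivative of 13 (lithium alkoxide of the tertiary alcohol, lithium on C-5) | CC(C)(O[Li])[C@@H]1Cc2c(O1)c(C[C@H]3OC3(C)C)c(F)c([Li])c2OCc2ccccc2 | intermediate
15 | 1-[(2S)-4-(benzyloxy)-7-{[(2R)-3,3-dimethyloxiran-2-yl]methyl}-6-fluoro-2-(2-hydroxypropan-2-yl)-2,3-dihydro-1-benzofuran-5-yl]-2-methylpropan-1-one | CC(C)(O)[C@@H]1Cc2c(O1)c(C[C@H]3OC3(C)C)c(F)c(C(=O)C(C)C)c2OCc2ccccc2 | intermediate
16 | 1-[(2S)-7-{[(2R)-3,3-dimethyloxiran-2-yl]methyl}-6-fluoro-4-hydroxy-2-(2-hydroxypropan-2-yl)-2,3-dihydro-1-benzofuran-5-yl]-2-methylpropan-1-one | CC(C)(O)[C@@H]1Cc2c(O1)c(C[C@H]3OC3(C)C)c(F)c(C(=O)C(C)C)c2O | intermediate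
17 | 1-[(2S)-7-{[(2R)-3,3-dimethyloxiran-2-yl]methyl}-6-fluoro-2-(2-hydroxypropan-2-yl)-4-[(2-methylbut-3-en-2-yl)oxy]-2,3-dihydro-1-benzofuran-5-yl]-2-methylpropan-1-one | CC(C)(O)[C@@H]1Cc2c(O1)c(C[C@H]3OC3(C)C)c(F)c(C(=O)C(C)C)c2OC(C)(C)C=C | intermediate
18 | (2S,3aS)-7-{[(2R)-3,3-dimethyloxiran-2-yl]methyl}-6-fluoro-2-(2-hydroxypropan-2-yl)-3a-(3-methylbut-2-en-1-yl)-5-(2-methylpropanoyl)-3,3a-dihydro-1-benzofuran-4(2H)-one | CC(C)=CC[C@]12C[C@@H](C(C)(C)O)OC1=C(C[C@H]1OC1(C)C)C(F)=C(C(=O)C(C)C)C2=O | intermediate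
19 | (2S,3aR)-7-{[(2R)-3,3-dimethyloxiran-2-yl]methyl}-4-hydroxy-2-(2-hydroxypropan-2-yl)-3a-(3-methylbut-2-en-1-yl)-5-(2-methylpropanoyl)-3,3a-dihydro-1-benzofuran-6(2H)-one (CNP0395488.1) | CC(C)=CC[C@]12C[C@@H](C(C)(C)O)OC1=C(C[C@H]1OC1(C)C)C(=O)C(C(=O)C(C)C)=C2O | target

**Step count and risks**

Total step count: 8. Longest linear sequence: 8 (steps 1 to 8 from 1; 2 enters in steps 1 and 3).

Steps most likely to fail:

1. Step 8. The rearrangement has to dearomatise a ring that carries fluorine where the third oxygen will be, so the dienone is less stabilised than in an all-oxygen acylphloroglucinol. The position of the equilibrium, the choice of C-3a over the acyl-bearing C-5 and the facial selectivity are all unproven. The freshly formed acidic enol also sits next to an oxirane. Fallback, setting out from 15 and coming back at 19: the ketone-activated fluorine of 15 is displaced with sodium 2-(trimethylsilyl)ethoxide (THF, 25 °C) to give the 6-[2-(trimethylsilyl)ethoxy] ketone F3. Hydrogenolysis (H2, Pd/C) gives the phenol F4, and the palladium-catalysed etherification of step 7 gives the 1,1-dimethylallyl ether F5. Heating (PhMe, 100 °C) then rearranges a fully oxygenated ether to the silylethyl vinylogous ester F6, from which Bu4NF (THF, 0 °C, pH 6 buffer) releases 19.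

2. Step 4. The fluorine to be displaced is activated only by a meta fluorine and sits between two alkyl groups. The tertiary alkoxide could close a six-membered ring instead, and the oxirane has to survive hot alkoxide. Fallback, setting out from 12 and coming back at 15: diol 12 is metalated at its ring C–H with lithium 2,2,6,6-tetramethylpiperidide (3.3 equiv, THF, −78 °C) and acylated with the Weinreb amide of step 5 to give the ring-open aryl ketone F1. The fluorine to be displaced is now para to the carbonyl, so K2CO3 in DMF at 40 °C closes the dihydrofuran and gives 15 directly.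

3. Step 7. The phenol is chelated to the ketone and flanked on both sides, and the tertiary ether can isomerise to the linear prenyl ether or ionise on silica. Fallback, setting out from 16 and coming back at 17: alkylation with 3-chloro-3-methylbut-1-yne (CuCl2 1 mol %, DBU, MeCN, 0 °C) gives the 1,1-dimethylpropargyl ether F2. Semi-hydrogenation (H2, Pd/CaCO3 poisoned with Pb(OAc)2, quinoline, EtOAc) then gives 17.

**Further compounds**

F1 | step 4 | 1-{2-(benzyloxy)-3-[(2S)-2,3-dihydroxy-3-methylbutyl]-5-{[(2R)-3,3-dimethyloxiran-2-yl]methyl}-4,6-difluorophenyl}-2-methylpropan-1-one | CC(C)(O)[C@@H](O)Cc1c(F)c(C[C@H]2OC2(C)C)c(F)c(C(=O)C(C)C)c1OCc1ccccc1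
F2 | step 7 | 1-[(2S)-7-{[(2R)-3,3-dimethyloxiran-2-yl]methyl}-6-fluoro-2-(2-hydroxypropan-2-yl)-4-[(2-methylbut-3-yn-2-yl)oxy]-2,3-dihydro-1-benzofuran-5-yl]-2-methylpropan-1-one | CC(C)(O)[C@@H]1Cc2c(O1)c(C[C@H]3OC3(C)C)c(F)c(C(=O)C(C)C)c2OC(C)(C)C#C
F3 | step 8 | 1-[(2S)-4-(benzyloxy)-7-{[(2R)-3,3-dimethyloxiran-2-yl]methyl}-2-(2-hydroxypropan-2-yl)-6-[2-(trimethylsilyl)ethoxy]-2,3-dihydro-1-benzofuran-5-yl]-2-methylpropan-1-one | CC(C)(O)[C@@H]1Cc2c(O1)c(C[C@H]3OC3(C)C)c(OCC[Si](C)(C)C)c(C(=O)C(C)C)c2OCc2ccccc2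
F4 | step 8 | 1-[(2S)-7-{[(2R)-3,3-dimethyloxiran-2-yl]methyl}-4-hydroxy-2-(2-hydroxypropan-2-yl)-6-[2-(trimethylsilyl)ethoxy]-2,3-dihydro-1-benzofuran-5-yl]-2-methylpropan-1-one | CC(C)(O)[C@@H]1Cc2c(O1)c(C[C@H]3OC3(C)C)c(OCC[Si](C)(C)C)c(C(=O)C(C)C)c2O
F5 | step 8 | 1-[(2S)-7-{[(2R)-3,3-dimethyloxiran-2-yl]methyl}-2-(2-hydroxypropan-2-yl)-4-[(2-methylbut-3-en-2-yl)oxy]-6-[2-(trimethylsilyl)ethoxy]-2,3-dihydro-1-benzofuran-5-yl]-2-methylpropan-1-one | CC(C)(O)[C@@H]1Cc2c(O1)c(C[C@H]3OC3(C)C)c(OCC[Si](C)(C)C)c(C(=O)C(C)C)c2OC(C)(C)C=C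
F6 | step 8 | (2S,3aS)-7-{[(2R)-3,3-dimethyloxiran-2-yl]methyl}-2-(2-hydroxypropan-2-yl)-3a-(3-methylbut-2-en-1-yl)-5-(2-methylpropanoyl)-6-[2-(trimethylsilyl)ethoxy]-3,3a-dihydro-1-benzofuran-4(2H)-one | CC(C)=CC[C@]12C[C@@H](C(C)(C)O)OC1=C(C[C@H]1OC1(C)C)C(OCC[Si](C)(C)C)=C(C(=O)C(C)C)C2=O
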